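(The numbers in the tables come from a simulation with made-up constants; scatter was added.)

In a closed flask of constant volume, what leaves one species stays in another. So a fall in the elm run's sum of starting material and target meant that something I did not read was taking it up. That sum went from 98.1% at 4.00 min to 55.2% at 60.0 min.

| flask | starting material | partner | second substrate | third substrate | temperature | remark | time |
|---|---|---|---|---|---|---|---|
| elm | 0.22 M | 0.22 M | 2.2 M | 0.22 M | −18 °C | run made earlier |  |
| alder | 0.88 M | 0.22 M | 2.2 M | 0.22 M | −1 °C | run made earlier |  |
| Tuesday's | 0.44 M | 0.220 M | 2.20 M | 0.220 M | 5 °C |  | 15 min |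
| Wednesday's | 0.44 M | 0.220 M | 2.20 M | 0.220 M |  | at −25 °C until 10 min, from then on at 5 °C | 15 min |
| Sunday's | 0.44 M | 0.220 M | 2.20 M | 0.220 M | −25 °C |  | 15 min |
| Monday's | 0.44 M | 0.220 M | 2.20 M | 0.220 M | −10 °C |  | 15 min |

- elm (time / min: target / %, starting material / %): 4.00: 47.5, 50.6; 8.00: 53.2, 40.0; 15.0: 50.7, 35.0; 30.0: 38.0, 34.7; 60.0: 21.2, 34.0
- alder (time / min: target / %, starting material / %): 1.33: 16.5, 79.8; 2.50: 12.2, 79.6; 5.00: 6.5, 79.8; 10.0: 2.2, 79.0; 20.0: 0, 79.9

(readings scatter by 0.5 percentage points)

- what was read earlier has a scatter of 0.5 percentage points, one standard deviation

* the flask with the highest amount of target, in percent of the starting material charged ("all alike" if they lie within 1.5 percentage points) (Tuesday's / Wednesday's / Sunday's / Monday's / all alike)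
* final target, as a percentage of the starting material charged, in Tuesday's
* final target, as a percentage of the starting material charged, in Wednesday's
* final target, as a percentage of the starting material charged, in Sunday's
* final target, as a percentage of the starting material charged, in Monday's

Between the last two elm readings, starting material moved by 0.7 percentage points and target by 17 points, far more than starting material, so I read that stretch as plain first-order loss of target: a fixed fraction goes each minute. The logarithm of the fall over the time gave a rate constant of 0.0195 min⁻¹ at −18 °C. The first and third alder readings, where starting material stood flat, gave 0.254 min⁻¹ at −1 °C.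

I took the logarithm of this constant as straight in temperature, which is my own simplification. The loss constant, the first-order rate constant at which target disappears at a flask's temperature, then came to 0.00676 min⁻¹ for Sunday's, extrapolated below the two runs, 0.0652 min⁻¹ for Monday's, between them, and 0.628 min⁻¹ at 5 °C, extrapolated above them. Its use is the survival factor, exp(−kt), the fraction of target still there after a time t.

Partner, c(partner) = 0.220 M, is the limiting reagent, charged at half of the starting material. As a rough reckoning of my own, I multiplied that share by the survival factor over the whole time, as if target stood there from the start. This gave 45.2% for Sunday's, 18.8% for Monday's, 2.02% for Wednesday's and 0.00403% for Tuesday's. Sunday's led.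

The forecast also named Sunday's, with 40.5% there (37% to 44%), 15.2% in Monday's, 2.4% in Wednesday's and 0.01% in Tuesday's. Its ground was that “Formation takes only minutes, and the rest of the time is loss”. Its Sunday's and Monday's figures lay lower than mine, and its Wednesday's and Tuesday's figures higher.

The simulation gave Sunday's as the best flask: 39.5% there, 14.9% in Monday's, 2.64% in Wednesday's and 0.0104% in Tuesday's, each inside the forecast's range.

    target → over-reaction product (k = 0.549 min⁻¹, Ea = 85.0 kJ mol⁻¹)
    starting material + partner → target (k = 5.94 M⁻¹ min⁻¹, Ea = 37.0 kJ mol⁻¹)
    second substrate + partner → second product (k = 0.170 M⁻¹ min⁻¹, Ea = 68.0 kJ mol⁻¹)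
    third substrate + partner → third product (k = 3.92 M⁻¹ min⁻¹, Ea = 61.0 kJ mol⁻¹)
    (constants at 5 °C)

Sunday's had not come to rest at 15.0 min. At 150 min starting material still stood at 56.7%, but target had gone from 39.5% to 16.8% and over-reaction product from 3.25% to 26.6%. Sunday's loss constant over the added time gives a survival factor of 40.2%, hence 15.9% of target against the 16.8% found. In Wednesday's, the warm constant over the last 5.00 min takes 39.3% to 1.70% against the 2.64% found, and ten times the time brought that flask to 0% target and 42.7% over-reaction product.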